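**Plan**

1. Retrosynthesis: the two ester C–O bonds are cut first (malonate at O3, 3-methylpentanoate at O15), then C6–C7 of ring B, then C9–C10; this leaves an achiral ring A allylic alcohol 8 and an achiral E-heptenoic acid 15.
2. Forward: ring A is bought as a dione and carried as a ketal; an ester-enolate [3,3] rearrangement joins the chain at C9–C10 and leaves an exocyclic C5=C6 olefin; the acid carbon is turned into the E-alkenyl iodide C7=C8(CH3); ring B is then closed at C6–C7 and the two esters are added last.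
3. Enabling feature: in ring B the allylic carbon C6 is bonded to the olefinic carbon C7 of the C7=C8 double bond, and its other neighbour C5 is a tertiary ring-fusion carbon between the quaternary carbons C4 and C10. A C7 alkenyl radical can therefore add only to C6 of a C5=C6 methylidene on ring A (6-endo), brings the olefin with it, and leaves C5 to be set by hydrogen transfer.
4. Stereochemistry: C9 and C10 are set together in the reagent-controlled Claisen step; C5 follows from C10 in the ring closure; C3 follows from the decalin (bulky hydride, axial alcohol); the E C13=C14 olefin comes from syn-carboalumination; the acyl stereocentre is bought.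

Key step: step 14

Remark: carbons are called by labdane locants throughout, also in the open precursors (ring A = C1–C5 and C10, ring B = C5–C10, chain C11–C16, C17 on C8, C20 on C10); configurations are those of the CIP descriptors and the SMILES (5S,9R,10S means H5 and H9 both trans to the C10 methyl).

Assumption: the (4S,5S) boron controller is taken to give the (2S,8S) acid 19; the sense of induction at this tetrasubstituted allyl terminus would be fixed by correlation in the first run, and the (4R,5R) controller, which gives the mirror-image acid, used if it proved opposite.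

**Route**

Step 1
Reactants: 1 2,2-dimethylcyclohexane-1,3-dione
Product: 2 6,6-dimethyl-1,4-dioxaspiro[4.5]decan-7-one
Conditions: HOCH2CH2OH (1.1 equiv), TsOH (cat.), PhH, reflux, Dean–Stark trap
Reagents that add atoms: ethylene glycol OCCO
Why: acid-catalysed ketalisation stops at the mono-ketal because the second carbonyl then lies between the quaternary carbon and the new ketal; this masks the future C3 ketone.

Step 2
Reactants: 2 6,6-dimethyl-1,4-dioxaspiro[4.5]decan-7-one
Product: 4 rac-6,6,8-trimethyl-1,4-dioxaspiro[4.5]decan-7-one, via lithium enolate 3 (not isolated)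
Conditions: LiN(i-Pr)2, THF, −78 °C; MeI, −78 to 0 °C
Reagents that add atoms: iodomethane CI
Why: enolate alkylation is regiospecific because the ketone has α-hydrogens on one side only; the new stereocentre is of no account since it becomes sp2 in step 3.

Step 3
Reactants: 4 rac-6,6,8-trimethyl-1,4-dioxaspiro[4.5]decan-7-one
Product: 6 6,6,8-trimethyl-1,4-dioxaspiro[4.5]dec-7-en-7-yl trifluoromethanesulfonate, via potassium enolate 5 (not isolated)
Conditions: KN(SiMe3)2, THF, −78 to 0 °C; PhNTf2, 0 °C to rt
Reagents that add atoms: N-phenylbis(trifluoromethanesulfonimide) O=S(=O)(N(c1ccccc1)S(=O)(=O)C(F)(F)F)C(F)(F)F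
Why: enol triflate formation can give only the tetrasubstituted C5=C10 enolate, as known for 2,2,6-trimethylcyclohexanone.

Step 4
Reactants: 6 6,6,8-trimethyl-1,4-dioxaspiro[4.5]dec-7-en-7-yl trifluoromethanesulfonate
Product: 7 methyl 6,6,8-trimethyl-1,4-dioxaspiro[4.5]dec-7-ene-7-carboxylate
Conditions: Pd(OAc)2 (cat.), PPh3, CO (1 atm), MeOH, Et3N, DMF, 60 °C
Reagents that add atoms: carbon monoxide [C-]#[O+]; methanol CO
Why: palladium-catalysed alkoxycarbonylation of an enol triflate (oxidative addition, CO insertion, methanolysis) installs C6, as precedented for 2,6,6-trimethylcyclohexenyl triflates.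

Step 5
Reactants: 7 methyl 6,6,8-trimethyl-1,4-dioxaspiro[4.5]dec-7-ene-7-carboxylate
Product: 8 (6,6,8-trimethyl-1,4-dioxaspiro[4.5]dec-7-en-7-yl)methanol
Conditions: i-Bu2AlH (2.5 equiv), CH2Cl2, −78 to 0 °C; aq. KNaC4H4O6
Reagents that add atoms: none
Why: 1,2-reduction of the unsaturated ester by the aluminium hydride gives the allylic alcohol and leaves the ketal untouched.

Step 6
Reactants: 9 5-chloropent-1-yne
Product: 12 (2E)-6-chloro-3-methylhex-2-en-1-ol, via alkenylalane 10 (not isolated), via lithium aluminate 11 (not isolated)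
Conditions: Me3Al (2 equiv), Cp2ZrCl2 (0.25 equiv), CH2Cl2, 0 °C to rt; n-BuLi, THF, −78 °C; (CH2O)n, rt
Reagents that add atoms: trimethylaluminium C[Al](C)C; formaldehyde (as paraformaldehyde) C=O
Why: zirconium-catalysed carboalumination adds methyl and aluminium syn across the alkyne and the aluminate is hydroxymethylated with retention, which fixes the E geometry of the future C13=C14 olefin.

Step 7
Reactants: 12 (2E)-6-chloro-3-methylhex-2-en-1-ol
Product: 13 tert-butyl{[(2E)-6-chloro-3-methylhex-2-en-1-yl]oxy}dimethylsilane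
Conditions: t-BuMe2SiCl, imidazole, CH2Cl2, rt
Reagents that add atoms: tert-butylchlorodimethylsilane CC(C)(C)[Si](C)(C)Cl
Why: standard silylation of the primary allylic alcohol gives a group that survives the bases, the boron reagent and the aluminium reagent used later.

Step 8
Reactants: 13 tert-butyl{[(2E)-6-chloro-3-methylhex-2-en-1-yl]oxy}dimethylsilane
Product: 15 (5E)-7-[(tert-butyldimethylsilyl)oxy]-5-methylhept-5-enoic acid, via Grignard reagent 14 (not isolated)
Conditions: Mg, BrCH2CH2Br (cat.), THF, reflux; CO2, −20 °C; aq. citric acid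
Reagents that add atoms: carbon dioxide O=C=O
Why: Grignard formation from the primary chloride and carboxylation add the acid carbon (C8) without touching the silyl ether or the trisubstituted olefin.

Step 9
Reactants: 8 (6,6,8-trimethyl-1,4-dioxaspiro[4.5]dec-7-en-7-yl)methanol; 15 (5E)-7-[(tert-butyldimethylsilyl)oxy]-5-methylhept-5-enoic acid
Product: 16 (6,6,8-trimethyl-1,4-dioxaspiro[4.5]dec-7-en-7-yl)methyl (5E)-7-[(tert-butyldimethylsilyl)oxy]-5-methylhept-5-enoate
Conditions: DCC, DMAP, CH2Cl2, rt
Reagents that add atoms: none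
Why: Steglich esterification joins the two achiral halves through the primary allylic alcohol.

Step 10
Reactants: 16 (6,6,8-trimethyl-1,4-dioxaspiro[4.5]dec-7-en-7-yl)methyl (5E)-7-[(tert-butyldimethylsilyl)oxy]-5-methylhept-5-enoate
Product: 19 (2S,5E)-7-[(tert-butyldimethylsilyl)oxy]-5-methyl-2-[(8S)-6,6,8-trimethyl-7-methylidene-1,4-dioxaspiro[4.5]decan-8-yl]hept-5-enoic acid, via boron ketene acetal 17 (not isolated), via boryl ester 18 (not isolated)
Conditions: (4S,5S)-bromoborane controller (made from the bis-sulfonamide and BBr3, CH2Cl2), i-Pr2NEt, CH2Cl2, −78 °C; then −20 °C, several days; aq. work-up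
Reagents that add atoms: none
Why: soft enolisation should give the Z(O) boron ketene acetal (C11 cis to O–B), which undergoes an enantioselective boron-mediated Ireland–Claisen rearrangement through a chair transition state with the C10 methyl and H9 both axial, so C9 and C10 are set together (H9 anti to the methyl) while the C2-symmetric sulfonamide ligand on boron selects the enolate face and hence the absolute configuration.

Step 11
Reactants: 19 the (2S,8S) acid of step 10
Product: 21 (3S,6E)-8-[(tert-butyldimethylsilyl)oxy]-6-methyl-3-[(8S)-6,6,8-trimethyl-7-methylidene-1,4-dioxaspiro[4.5]decan-8-yl]oct-6-en-2-one, via dilithium diolate 20 (not isolated)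
Conditions: MeLi (3 equiv), Et2O, 0 °C to rt; Me3SiCl; aq. NH4Cl
Reagents that add atoms: methyllithium [Li]C
Why: addition of the organolithium to the lithium carboxylate stops at the dilithium diolate, which gives the methyl ketone on work-up (ketone synthesis from a carboxylic acid); this adds C7.

Step 12
Reactants: 21 the methyl ketone of step 11
Product: 24 tert-butyldimethyl{[(2E,6R)-3-methyl-6-[(8S)-6,6,8-trimethyl-7-methylidene-1,4-dioxaspiro[4.5]decan-8-yl]oct-2-en-7-yn-1-yl]oxy}silane, via lithium enolate 22 (not isolated), via enol phosphate 23 (not isolated)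
Conditions: LiN(i-Pr)2 (1.05 equiv), THF, −78 °C; ClP(O)(OEt)2; LiN(i-Pr)2 (2.3 equiv), −78 °C to rt; H2O
Reagents that add atoms: none
Why: ketone-to-alkyne conversion by enol phosphate elimination; kinetic deprotonation takes place at the methyl group and not at the hindered C9–H, so C9 should keep its configuration (its descriptor changes only through priorities).

Step 13
Reactants: 24 the terminal alkyne of step 12
Product: 26 tert-butyl{[(2E,6S,7E)-8-iodo-3,7-dimethyl-6-[(8S)-6,6,8-trimethyl-7-methylidene-1,4-dioxaspiro[4.5]decan-8-yl]octa-2,7-dien-1-yl]oxy}dimethylsilane, via alkenylalane 25 (not isolated)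
Conditions: Me3Al (3 equiv), Cp2ZrCl2 (0.5 equiv), H2O (1 equiv), CH2Cl2, −20 °C; I2, THF, −30 °C
Reagents that add atoms: trimethylaluminium C[Al](C)C; iodine I-I
Why: zirconium-catalysed syn-carboalumination puts the methyl group on C8 and aluminium on C7, and iodinolysis with retention gives the E-alkenyl iodide; the water-accelerated low-temperature variant is chosen to spare the ketal.

Step 14
Reactants: 26 the E-alkenyl iodide of step 13
Product: 27 (5S,9R,10S)-15-[(tert-butyldimethylsilyl)oxy]-3,3-(ethylenedioxy)labda-7,13E-diene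
Conditions: Bu3SnH (1.3 equiv, syringe pump), AIBN (0.2 equiv), PhH (0.005 M), 80 °C
Reagents that add atoms: none
Why: Bu3Sn• abstracts iodine to give the σ-alkenyl radical at C7, which inverts rapidly so that the E geometry of 26 is no obstacle; it adds to C6 of the exocyclic C5=C6 olefin and the tertiary C5 radical then takes hydrogen from Bu3SnH. The closest known reaction type is the tin hydride alkenyl radical cyclisation onto a 1,1-disubstituted olefin. Ring B closes in the 6-endo-trig mode, because the 5-exo mode would have to bond to C5, which is fully substituted and lies between the quaternary carbons C4 and C10, and any 5-exo radical would return to the 6-endo radical through the homoallyl–cyclopropylcarbinyl shuttle at high dilution. The one new stereocentre, C5, is set by substrate control: hydrogen should be delivered to the face opposite the C10 methyl and the axial C4 methyl, giving the trans ring fusion, as in hydrogen-atom-transfer reductions of ring-fusion olefins. The C7=C8 double bond is carried in by the radical itself, so its position cannot scramble. The step needs ring closure to outrun direct reduction and 1,5-hydrogen transfer from the allylic C12–H; slow addition of the hydride at high dilution and the gem-disubstitution at C10 are meant to secure this.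

Step 15
Reactants: 27 the decalin ketal of step 14
Product: 28 (5S,9R,10S)-15-hydroxylabda-7,13E-dien-3-one
Conditions: TsOH·H2O (0.2 equiv), acetone/H2O (10:1), 40 °C
Reagents that add atoms: water O
Why: acid hydrolysis removes the dioxolane and the primary silyl ether in one operation, and the trisubstituted C7=C8 olefin should not migrate under this mild acid.

Step 16
Reactants: 28 (5S,9R,10S)-15-hydroxylabda-7,13E-dien-3-one; 29 (3S)-3-methylpentanoic acid
Product: 30 (5S,9R,10S)-3-oxolabda-7,13E-dien-15-yl (3S)-3-methylpentanoate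
Conditions: DCC, DMAP, CH2Cl2, 0 °C to rt
Reagents that add atoms: none
Why: Steglich esterification of the primary allylic alcohol; the stereocentre of the acid is β to the carbonyl and cannot epimerise.

Step 17
Reactants: 30 (5S,9R,10S)-3-oxolabda-7,13E-dien-15-yl (3S)-3-methylpentanoate
Product: 31 (3S,5S,9R,10S)-3-hydroxylabda-7,13E-dien-15-yl (3S)-3-methylpentanoate
Conditions: LiBH(sec-Bu)3 (1.2 equiv), THF, −78 °C; H2O
Reagents that add atoms: none
Why: the bulky hydride should attack the C3 ketone along the equatorial path (the axial path is blocked by the syn-axial hydrogens at C1 and C5), giving the axial (3S) alcohol trans to the C10 methyl, as in reductions of 4,4-dimethyl-3-oxo terpenoids to their axial alcohols; the ester should survive at −78 °C.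

Step 18
Reactants: 31 (3S,5S,9R,10S)-3-hydroxylabda-7,13E-dien-15-yl (3S)-3-methylpentanoate; 32 2,2-dimethyl-1,3-dioxane-4,6-dione (Meldrum's acid)
Product: 33 (3S,5S,9R,10S)-3-[(carboxyacetyl)oxy]labda-7,13E-dien-15-yl (3S)-3-methylpentanoate (CNP0234792.1)
Conditions: toluene, 100 °C
Reagents that add atoms: none
Why: thermal ring-opening of Meldrum's acid by the alcohol gives the malonic half-ester directly with loss of acetone, so the free acid needs no protecting group.

**Compound list**

1 | 2,2-dimethylcyclohexane-1,3-dione | CC1(C)C(=O)CCCC1=O | starting material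
2 | 6,6-dimethyl-1,4-dioxaspiro[4.5]decan-7-one | O=C1CCCC2(OCCO2)C1(C)C | intermediate
3 | lithium 6,6-dimethyl-1,4-dioxaspiro[4.5]dec-7-en-7-olate | [Li]OC1=CCCC2(OCCO2)C1(C)C | intermediate
4 | rac-6,6,8-trimethyl-1,4-dioxaspiro[4.5]decan-7-one | CC1CCC2(OCCO2)C(C)(C)C1=O | intermediate
5 | potassium 6,6,8-trimethyl-1,4-dioxaspiro[4.5]dec-7-en-7-olate | [K]OC1=C(C)CCC2(OCCO2)C1(C)C | intermediate
6 | 6,6,8-trimethyl-1,4-dioxaspiro[4.5]dec-7-en-7-yl trifluoromethanesulfonate | CC1=C(OS(=O)(=O)C(F)(F)F)C(C)(C)C2(OCCO2)CC1 | intermediate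
7 | methyl 6,6,8-trimethyl-1,4-dioxaspiro[4.5]dec-7-ene-7-carboxylate | COC(=O)C1=C(C)CCC2(OCCO2)C1(C)C | intermediate
8 | (6,6,8-trimethyl-1,4-dioxaspiro[4.5]dec-7-en-7-yl)methanol | OCC1=C(C)CCC2(OCCO2)C1(C)C | intermediate
9 | 5-chloropent-1-yne | ClCCCC#C | starting material
10 | [(1E)-5-chloro-2-methylpent-1-en-1-yl]dimethylalane | ClCCC/C(C)=C/[Al](C)C | intermediate
11 | lithium butyl[(1E)-5-chloro-2-methylpent-1-en-1-yl]dimethylaluminate | [Li+].ClCCC/C(C)=C/[Al-](C)(C)CCCC | intermediate
12 | (2E)-6-chloro-3-methylhex-2-en-1-ol | ClCCC/C(C)=C/CO | intermediate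
13 | tert-butyl{[(2E)-6-chloro-3-methylhex-2-en-1-yl]oxy}dimethylsilane | ClCCC/C(C)=C/CO[Si](C)(C)C(C)(C)C | intermediate
14 | {(4E)-6-[(tert-butyldimethylsilyl)oxy]-4-methylhex-4-en-1-yl}magnesium chloride | Cl[Mg]CCC/C(C)=C/CO[Si](C)(C)C(C)(C)C | intermediate
15 | (5E)-7-[(tert-butyldimethylsilyl)oxy]-5-methylhept-5-enoic acid | OC(=O)CCC/C(C)=C/CO[Si](C)(C)C(C)(C)C | intermediate
16 | (6,6,8-trimethyl-1,4-dioxaspiro[4.5]dec-7-en-7-yl)methyl (5E)-7-[(tert-butyldimethylsilyl)oxy]-5-methylhept-5-enoate | CC(C)(C)[Si](C)(C)OC/C=C(\C)CCCC(=O)OCC1=C(C)CCC2(OCCO2)C1(C)C | intermediate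
17 | Z(O) boron ketene acetal of 16 bearing the (4S,5S)-1,3-bis{[3,5-bis(trifluoromethyl)phenyl]sulfonyl}-4,5-diphenyl-1,3,2-diazaborolidin-2-yl group on the enolate oxygen | CC(C)(C)[Si](C)(C)OC/C=C(\C)CC/C=C(/OCC1=C(C)CCC2(OCCO2)C1(C)C)OB1N(S(=O)(=O)c2cc(cc(c2)C(F)(F)F)C(F)(F)F)[C@@H](c2ccccc2)[C@H](c2ccccc2)N1S(=O)(=O)c1cc(cc(c1)C(F)(F)F)C(F)(F)F | intermediate
18 | O-boryl ester of acid 19 with the same (4S,5S)-diazaborolidine | CC(C)(C)[Si](C)(C)OC/C=C(\C)CC[C@H](C(=O)OB3N(S(=O)(=O)c4cc(cc(c4)C(F)(F)F)C(F)(F)F)[C@@H](c4ccccc4)[C@H](c4ccccc4)N3S(=O)(=O)c3cc(cc(c3)C(F)(F)F)C(F)(F)F)[C@]1(C)CCC2(OCCO2)C(C)(C)C1=C | intermediate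
19 | (2S,5E)-7-[(tert-butyldimethylsilyl)oxy]-5-methyl-2-[(8S)-6,6,8-trimethyl-7-methylidene-1,4-dioxaspiro[4.5]decan-8-yl]hept-5-enoic acid | CC(C)(C)[Si](C)(C)OC/C=C(\C)CC[C@H](C(=O)O)[C@]1(C)CCC2(OCCO2)C(C)(C)C1=C | intermediate
20 | dilithium 1,1-diolate formed from 19 and MeLi (C9 and C10 as in 19) | CC(C)(C)[Si](C)(C)OC/C=C(\C)CC[C@H](C(C)(O[Li])O[Li])[C@]1(C)CCC2(OCCO2)C(C)(C)C1=C | intermediate
21 | (3S,6E)-8-[(tert-butyldimethylsilyl)oxy]-6-methyl-3-[(8S)-6,6,8-trimethyl-7-methylidene-1,4-dioxaspiro[4.5]decan-8-yl]oct-6-en-2-one | CC(C)(C)[Si](C)(C)OC/C=C(\C)CC[C@H](C(C)=O)[C@]1(C)CCC2(OCCO2)C(C)(C)C1=C | intermediate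
22 | lithium enolate of 21 on the methyl side (C9 and C10 as in 21) | CC(C)(C)[Si](C)(C)OC/C=C(\C)CC[C@H](C(=C)O[Li])[C@]1(C)CCC2(OCCO2)C(C)(C)C1=C | intermediate
23 | diethyl enol phosphate of 21 on the methyl side (C9 and C10 as in 21) | CC(C)(C)[Si](C)(C)OC/C=C(\C)CC[C@H](C(=C)OP(=O)(OCC)OCC)[C@]1(C)CCC2(OCCO2)C(C)(C)C1=C | intermediate
24 | tert-butyldimethyl{[(2E,6R)-3-methyl-6-[(8S)-6,6,8-trimethyl-7-methylidene-1,4-dioxaspiro[4.5]decan-8-yl]oct-2-en-7-yn-1-yl]oxy}silane | CC(C)(C)[Si](C)(C)OC/C=C(\C)CC[C@H](C#C)[C@]1(C)CCC2(OCCO2)C(C)(C)C1=C | intermediate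
25 | E-alkenyl(dimethyl)alane from 24 (Al on C7 trans to C9, methyl on C8) | CC(C)(C)[Si](C)(C)OC/C=C(\C)CC[C@H](/C(C)=C/[Al](C)C)[C@]1(C)CCC2(OCCO2)C(C)(C)C1=C | intermediate
26 | tert-butyl{[(2E,6S,7E)-8-iodo-3,7-dimethyl-6-[(8S)-6,6,8-trimethyl-7-methylidene-1,4-dioxaspiro[4.5]decan-8-yl]octa-2,7-dien-1-yl]oxy}dimethylsilane | CC(C)(C)[Si](C)(C)OC/C=C(\C)CC[C@H](/C(C)=C/I)[C@]1(C)CCC2(OCCO2)C(C)(C)C1=C | intermediate
27 | (5S,9R,10S)-15-[(tert-butyldimethylsilyl)oxy]-3,3-(ethylenedioxy)labda-7,13E-diene | CC(C)(C)[Si](C)(C)OC/C=C(\C)CC[C@@H]1C(C)=CC[C@@H]2C(C)(C)C3(OCCO3)CC[C@@]12C | intermediate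
28 | (5S,9R,10S)-15-hydroxylabda-7,13E-dien-3-one | OC/C=C(\C)CC[C@@H]1C(C)=CC[C@@H]2C(C)(C)C(=O)CC[C@@]12C | intermediate
29 | (3S)-3-methylpentanoic acid | CC[C@H](C)CC(=O)O | starting material
30 | (5S,9R,10S)-3-oxolabda-7,13E-dien-15-yl (3S)-3-methylpentanoate | CC[C@H](C)CC(=O)OC/C=C(\C)CC[C@@H]1C(C)=CC[C@@H]2C(C)(C)C(=O)CC[C@@]12C | intermediate
31 | (3S,5S,9R,10S)-3-hydroxylabda-7,13E-dien-15-yl (3S)-3-methylpentanoate | CC[C@H](C)CC(=O)OC/C=C(\C)CC[C@@H]1C(C)=CC[C@@H]2C(C)(C)[C@@H](O)CC[C@@]12C | intermediate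
32 | 2,2-dimethyl-1,3-dioxane-4,6-dione (Meldrum's acid) | CC1(C)OC(=O)CC(=O)O1 | starting material
33 | (3S,5S,9R,10S)-3-[(carboxyacetyl)oxy]labda-7,13E-dien-15-yl (3S)-3-methylpentanoate | CC[C@H](C)CC(=O)OC/C=C(\C)CC[C@@H]1C(C)=CC[C@@H]2C(C)(C)[C@@H](OC(=O)CC(=O)O)CC[C@@]12C | target

**Count and risks**

Total step count: 18. Longest linear sequence: 15 steps (steps 1–5 and 9–18); the acid 15 is made in 3 steps (6–8) and joins at step 9.

Steps most likely to fail:

1. Step 14. Transfer of the allylic C12 hydrogen to the alkenyl radical (1,5-shift), or reduction by the tin hydride before ring closure, may outrun the 6-endo closure, and hydrogen delivery to C5 may not be fully face-selective.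

2. Step 10. Enantiofacial discrimination by the boron controller may be weak or reversed at a tetrasubstituted allyl terminus, and the Lewis-acidic boron may ionise the ketal or the allylic ester during the long reaction. The fallback sets out from ester 16 and comes back at 19. LiN(i-Pr)2 and Me3SiCl in THF/DMPU at −78 °C should give the Z-silyl ketene acetal F1, which rearranges on warming through the same chair to the racemic silyl ester F2 and, after aqueous work-up, the racemic acid F3 of the same relative configuration. Crystallisation with the 1-phenylethanamine enantiomer that precipitates the (2S,8S) acid should give the diastereomerically pure salt F4, and aqueous citric acid frees 19.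

3. Step 18. Acylation of the hindered axial C3 alcohol next to the quaternary C4 may be slow, and prolonged heating may decarboxylate the half-ester. The fallback sets out from 31 and comes back at 33. Acylation at room temperature with mono-2-(trimethylsilyl)ethyl malonate, DCC and DMAP should give the mixed malonate F5, and Bu4NF in THF at 0 °C removes the silylethyl group to give 33.

**Further compounds**

F1 | step 10 | Z-trimethylsilyl ketene acetal of ester 16 (C11 cis to O–Si) | CC(C)(C)[Si](C)(C)OC/C=C(\C)CC/C=C(/OCC1=C(C)CCC2(OCCO2)C1(C)C)O[Si](C)(C)C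
F2 | step 10 | racemic trimethylsilyl ester of acid 19 (both enantiomers, relative configuration as in 19) | CC(C)(C)[Si](C)(C)OC/C=C(\C)CC[C@H](C(=O)O[Si](C)(C)C)[C@]1(C)CCC2(OCCO2)C(C)(C)C1=C.CC(C)(C)[Si](C)(C)OC/C=C(\C)CC[C@@H](C(=O)O[Si](C)(C)C)[C@@]1(C)CCC2(OCCO2)C(C)(C)C1=C
F3 | step 10 | racemic acid (19 and its enantiomer) | CC(C)(C)[Si](C)(C)OC/C=C(\C)CC[C@H](C(=O)O)[C@]1(C)CCC2(OCCO2)C(C)(C)C1=C.CC(C)(C)[Si](C)(C)OC/C=C(\C)CC[C@@H](C(=O)O)[C@@]1(C)CCC2(OCCO2)C(C)(C)C1=C
F4 | step 10 | 1-phenylethanaminium salt of acid 19 (amine drawn without its configuration) | CC(C)(C)[Si](C)(C)OC/C=C(\C)CC[C@H](C(=O)[O-])[C@]1(C)CCC2(OCCO2)C(C)(C)C1=C.CC([NH3+])c1ccccc1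
F5 | step 18 | mixed malonate of 31: 2-(trimethylsilyl)ethyl ester at the free malonyl carboxyl | CC[C@H](C)CC(=O)OC/C=C(\C)CC[C@@H]1C(C)=CC[C@@H]2C(C)(C)[C@@H](OC(=O)CC(=O)OCC[Si](C)(C)C)CC[C@@]12C
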